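Numbering used below: ring carbons C1–C10 (C1 ketone, C2=C3 enol ether, C4 with exo-methylene C15, C5 carbinol, C6 lactone oxygen, C7, C8 ester, C9, C10 with methyl C14 and the ring oxygen); lactone carbons C11–C13.
Enabling feature: the furanone oxygen is a one-atom bridge between C3 and C10 of the ten-membered carbocycle, and the ring O–C10–C1(=O)–C2=C3 is the cyclodehydrated form of an α′-hydroxy-1,3-diketone whose hydroxyl sits on the methyl-bearing quaternary C10. Cutting O–C3 across the ring leaves a monocyclic cyclodecane-1,3-dione with a tertiary carbinol.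
The dione is carried as an isoxazoline from nitrile oxide cycloaddition onto the vinyl group of (R)-linalool (supplies C1, C2, C7–C10, C14, the C10 stereocentre and the future furanone oxygen). The nitrile oxide comes from 2-deoxy-L-ribose (supplies C3–C6, the C5 stereocentre, the C5 hydroxyl oxygen and the lactone ring oxygen).
The carbocycle is cut at C6–C7: macrocyclising CrCl2-mediated allylation of the C6 aldehyde by a 2-(bromomethyl)enoate (C11–C13 from methyl propiolate), then lactonisation. C8–O comes from proline α-aminoxylation, C15 from an Eschenmoser methylenation, the ester from late acylation.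
Ring order: isoxazoline (temporary) → ten-membered carbocycle → α-methylene-γ-lactone → isoxazoline opened → furanone last, by oxidation and transannular cyclodehydration.

Key step: step 22

Remark on the chemistry: the isoxazoline carbon C1 and the carbinol carbon of the Baylis–Hillman-type adduct form as epimer mixtures that converge later, so they are left undefined in the SMILES; 2-deoxy-L-ribose is drawn open-chain.

Step 1
Reactants: 1 (R)-(−)-linalool [(3R)-3,7-dimethylocta-1,6-dien-3-ol]
Product: 2 (3R)-3,7-dimethyl-3-(triethylsilyloxy)octa-1,6-diene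
Conditions: Et3SiOTf, 2,6-lutidine, CH2Cl2, −78 °C to 0 °C
Reagents that add atoms: triethylsilyl trifluoromethanesulfonate, CC[Si](CC)(CC)OS(=O)(=O)C(F)(F)F
Why: O-Silylation with a silyl triflate and a hindered base works even on a tertiary allylic alcohol and masks the C10 hydroxyl (the later furanone oxygen) so that it cannot form a lactol with the C7 aldehyde; the stereocentre is not touched.

Step 2
Reactants: 2 (3R)-3,7-dimethyl-3-(triethylsilyloxy)octa-1,6-diene
Product: 4 (4R)-4-methyl-4-(triethylsilyloxy)hex-5-enal, via secondary ozonide 3 (not isolated)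
Conditions: O3 (1 equiv, Sudan Red 7B end point), CH2Cl2, −78 °C; then Me2S, −78 °C to rt
Reagents that add atoms: ozone, [O-][O+]=O
Why: Chemoselective ozonolysis: electrophilic ozone cleaves the electron-rich trisubstituted alkene much faster than the vinyl group next to the quaternary carbon, and reductive work-up should give the C7 aldehyde.

Step 3
Reactants: 4 (4R)-4-methyl-4-(triethylsilyloxy)hex-5-enal
Product: 6 (2R,4R)-4-methyl-2-(N-phenylaminooxy)-4-(triethylsilyloxy)hex-5-en-1-ol, via anilinooxy aldehyde 5 (not isolated)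
Conditions: PhNO, L-proline (20 mol%), DMSO, rt; then NaBH4, EtOH, 0 °C
Reagents that add atoms: nitrosobenzene, O=Nc1ccccc1
Why: Proline-catalysed α-aminoxylation (O-nitroso aldol through the enamine): the (E)-enamine of L-proline attacks the nitroso oxygen on the face fixed by the carboxylic acid hydrogen bond, which sets C8 as R under catalyst control, and reduction in the same flask prevents epimerisation.

Step 4
Reactants: 6 (2R,4R)-4-methyl-2-(N-phenylaminooxy)-4-(triethylsilyloxy)hex-5-en-1-ol
Product: 7 (2R,4R)-4-methyl-4-(triethylsilyloxy)hex-5-ene-1,2-diol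
Conditions: Zn, AcOH, THF, rt
Reagents that add atoms: none
Why: Reductive N–O cleavage: zinc in acetic acid breaks the weak N–O bond of the O-alkyl-N-arylhydroxylamine without touching the vinyl group or the tertiary silyl ether.

Step 5
Reactants: 7 (2R,4R)-4-methyl-4-(triethylsilyloxy)hex-5-ene-1,2-diol
Product: 8 (4R)-2-(4-methoxyphenyl)-4-[(2R)-2-methyl-2-(triethylsilyloxy)but-3-enyl]-1,3-dioxolane (both acetal epimers)
Conditions: 4-MeOC6H4CH(OMe)2, pyridinium p-toluenesulfonate (PPTS, cat.), CH2Cl2, rt
Reagents that add atoms: 4-methoxybenzaldehyde dimethyl acetal, COc1ccc(C(OC)OC)cc1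
Why: Acid-catalysed transacetalisation of the terminal 1,2-diol gives the five-membered p-methoxybenzylidene acetal, whose new acetal centre is lost in the next step.

Step 6
Reactants: 8 the p-methoxybenzylidene acetal
Product: 9 (2R,4R)-2-(4-methoxybenzyloxy)-4-methyl-4-(triethylsilyloxy)hex-5-en-1-ol
Conditions: iBu2AlH, CH2Cl2, −78 °C to 0 °C
Reagents that add atoms: none
Why: Regioselective reductive acetal opening: the aluminium hydride coordinates the less hindered primary oxygen and delivers hydride to the acetal carbon, so the PMB group should stay on the secondary C8 oxygen and the primary C7 alcohol is freed.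

Step 7
Reactants: 10 2-deoxy-L-ribose [(3R,4S)-3,4,5-trihydroxypentanal]
Product: 11 2-deoxy-L-ribose diethyl dithioacetal [(2S,3R)-5,5-bis(ethylsulfanyl)pentane-1,2,3-triol]
Conditions: EtSH, conc. HCl, 0 °C
Reagents that add atoms: ethanethiol, CCS
Why: Dithioacetal formation traps the sugar in its open-chain form and protects the future C3 aldehyde carbon.

Step 8
Reactants: 11 2-deoxy-L-ribose diethyl dithioacetal
Product: 12 (1R)-1-[(4S)-2,2-dimethyl-1,3-dioxolan-4-yl]-3,3-bis(ethylsulfanyl)propan-1-ol
Conditions: 2,2-dimethoxypropane, TsOH·H2O (cat.), acetone, 0 °C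
Reagents that add atoms: 2,2-dimethoxypropane, COC(C)(C)OC
Why: Acetonide formation favours the terminal monosubstituted dioxolane, which leaves only the C5 hydroxyl free.

Step 9
Reactants: 12 the terminal acetonide
Product: 13 tert-butyldimethylsilyl ether of 12 at the (1R)-carbinol
Conditions: tBuMe2SiCl, imidazole, DMF, rt
Reagents that add atoms: tert-butyldimethylsilyl chloride, CC(C)(C)[Si](C)(C)Cl
Why: Standard O-silylation of the remaining secondary alcohol; the bulky non-chelating silyl ether is chosen to enforce Felkin–Anh control later at C6.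

Step 10
Reactants: 13 the silylated dithioacetal
Product: 14 (3R)-3-(tert-butyldimethylsilyloxy)-3-[(4S)-2,2-dimethyl-1,3-dioxolan-4-yl]propanal
Conditions: MeI, NaHCO3, MeCN/H2O, 40 °C
Reagents that add atoms: water, O
Why: Dithioacetal hydrolysis by S-methylation and buffered hydrolysis of the sulfonium salt releases the aldehyde while the acetonide and the silyl ether are kept.

Step 11
Reactants: 14 the β-silyloxy aldehyde
Product: 16 2-{(R)-(tert-butyldimethylsilyloxy)[(4S)-2,2-dimethyl-1,3-dioxolan-4-yl]methyl}prop-2-enal, via Mannich base 15 (not isolated)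
Conditions: CH2=NMe2 I (Eschenmoser's salt), Et3N, CH2Cl2, rt
Reagents that add atoms: N,N-dimethylmethyleneiminium iodide, C=[N+](C)C.[I-]
Why: Mannich reaction followed by elimination of dimethylamine (α-methylenation of an aldehyde) installs C15, and once the α-carbon is fully substituted the β-silyloxy group can no longer be eliminated.

Step 12
Reactants: 16 the α-methylene aldehyde
Product: 17 (E)-oxime of 16
Conditions: NH2OH·HCl, NaOAc, EtOH/H2O, 0 °C
Reagents that add atoms: hydroxylamine hydrochloride, [NH3+]O.[Cl-]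
Why: Oxime formation by 1,2-addition of hydroxylamine in a buffered medium gives the nitrile oxide precursor.

Step 13
Reactants: 17 the oxime; 9 (2R,4R)-2-(4-methoxybenzyloxy)-4-methyl-4-(triethylsilyloxy)hex-5-en-1-ol
Product: 20 isoxazoline alcohol [(2R,4R)-4-{3-[1-((R)-(tert-butyldimethylsilyloxy)((4S)-2,2-dimethyl-1,3-dioxolan-4-yl)methyl)ethenyl]-4,5-dihydroisoxazol-5-yl}-2-(4-methoxybenzyloxy)-4-(triethylsilyloxy)pentan-1-ol; both epimers at the isoxazoline C5 (= C1)], via hydroximoyl chloride 18 (not isolated), via nitrile oxide 19 (not isolated)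
Conditions: N-chlorosuccinimide, pyridine (cat.), CH2Cl2, 0 °C to rt; then 9, Et3N (syringe pump), CH2Cl2, 0 °C to rt
Reagents that add atoms: none
Why: Huisgen 1,3-dipolar cycloaddition of the slowly released nitrile oxide onto the only alkene of 9 places the oxygen on the substituted carbon C1 and stores C1–C3 as a latent β-hydroxy ketone; the new C1 centre forms as a mixture that is erased in step 22.

Step 14
Reactants: 20 the isoxazoline alcohol
Product: 21 isoxazoline aldehyde (C7 alcohol of 20 oxidised to the aldehyde; 5R 8R 10R; C1 epimers)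
Conditions: Dess–Martin periodinane, pyridine, CH2Cl2, 0 °C to rt
Reagents that add atoms: none
Why: Dess–Martin oxidation converts the primary alcohol into the α-alkoxy aldehyde under buffered conditions that should not epimerise C8.

Step 15
Reactants: 21 the isoxazoline aldehyde
Product: 22 Baylis–Hillman-type adduct (C7 is now CH(OH) carrying C(=CH2)CO2Me; C7 and C1 epimers; otherwise as 21)
Conditions: methyl propiolate, iBu2AlH, N-methylmorpholine N-oxide, THF, 0 °C; then 21, −78 °C to 0 °C
Reagents that add atoms: methyl propiolate, C#CC(=O)OC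
Why: Vinylalumination: hydroalumination of methyl propiolate gives the α-aluminated acrylate, which adds to the aldehyde at low temperature; the new carbinol centre is formed unselectively and is destroyed in step 16.

Step 16
Reactants: 22 the Baylis–Hillman-type adduct
Product: 23 (Z)-allylic bromide (C7H=C11(CH2Br)CO2Me with CH2Br cis to C8; otherwise as 22)
Conditions: N-bromosuccinimide, Me2S, CH2Cl2, −20 °C to rt
Reagents that add atoms: N-bromosuccinimide, O=C1CCC(=O)N1Br
Why: The bromodimethylsulfonium reagent activates the allylic alcohol and bromide attacks with allylic transposition (SN2′) to give the conjugated (Z)-2-(bromomethyl)enoate, the thermodynamically preferred trisubstituted alkene.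

Step 17
Reactants: 23 the (Z)-allylic bromide
Product: 24 bromo aldehyde (dioxolane of 23 cut down to the C6 aldehyde; 5R 8R 10R; C1 epimers)
Conditions: H5IO6, EtOAc, 0 °C to rt
Reagents that add atoms: none
Why: Periodic acid hydrolyses the terminal acetonide and cleaves the freed 1,2-diol in one operation (glycol cleavage), leaving the silyl and PMB ethers; the labile α-silyloxy β,γ-unsaturated aldehyde is used crude.

Step 18
Reactants: 24 the bromo aldehyde
Product: 26 macrocyclic lactone (ten-membered carbocycle C1–C10 bridged between C1 and C3 by the isoxazoline N–O; trans-fused α-methylene-γ-lactone at C6/C7; 8-OPMB; 10-OTES; 5-OTBS; 4-methylene; 5R 6S 7R 8R 10R; C1 epimers), via hydroxy ester 25 (not isolated)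
Conditions: CrCl2 (10 equiv), THF, rt, slow addition of 24 (final 2 mM); then PPTS (cat.), CH2Cl2, rt
Reagents that add atoms: none
Why: Nozaki–Hiyama-type allylation closes the ten-membered ring by attack of the allylchromium γ-carbon C7 on the C6 aldehyde and the alkoxide then lactonises: a chair-like transition state with the C8 substituent pseudo-equatorial should give the 6,7-anti (trans-lactone) relationship, the aldehyde should react on its Felkin–Anh face anti to the C5 silyloxy group, and the allyl unit on the face anti to C9 with the C8 hydrogen eclipsing the alkene, which together correspond to 6S and 7R.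

Step 19
Reactants: 26 the macrocyclic lactone
Product: 27 C8 alcohol (26 without the PMB group)
Conditions: 2,3-dichloro-5,6-dicyano-1,4-benzoquinone (DDQ), CH2Cl2/pH 7 buffer, 0 °C
Reagents that add atoms: none
Why: Oxidative PMB cleavage (single-electron oxidation of the electron-rich arene, then hydrolysis) frees only the C8 hydroxyl and spares silyl ethers, the isoxazoline and the α-methylene lactone.

Step 20
Reactants: 27 the C8 alcohol
Product: 28 C8 3-methylbutanoate of 27
Conditions: (Me2CHCH2CO)2O, 4-(dimethylamino)pyridine (DMAP), Et3N, CH2Cl2, 0 °C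
Reagents that add atoms: 3-methylbutanoic anhydride, CC(C)CC(=O)OC(=O)CC(C)C
Why: DMAP-catalysed acylation of the secondary alcohol installs the ester; it is introduced only now because an acyloxy group at C8 could be lost by 1,4-elimination from the allylchromium intermediate of step 18.

Step 21
Reactants: 28 the C8 ester
Product: 30 β-hydroxy ketone (isoxazoline of 28 opened: C1–OH, C2H2, C3=O conjugated to the C4 methylene; C1 epimers), via hydroxy imine 29 (not isolated)
Conditions: Mo(CO)6, MeCN/H2O, 80 °C, argon sparge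
Reagents that add atoms: water, O
Why: Reductive isoxazoline opening: Mo(CO)6 cleaves the N–O bond and the β-hydroxy imine is hydrolysed in the wet medium, a method that spares alkenes, enoates and esters and reveals the masked aldol.

Step 22
Reactants: 30 the β-hydroxy ketone
Product: 34 O-TBS furanone (the target carrying a tert-butyldimethylsilyl ether on the C5 oxygen), via cyclodecane-1,3-dione 31 (not isolated), via hydroxy dione 32 (not isolated), via bridged hemiketal 33 (not isolated)
Conditions: Dess–Martin periodinane, CH2Cl2, 0 °C to rt; then TsOH·H2O (cat.), THF/H2O, 0 °C to rt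
Reagents that add atoms: none
Why: Dess–Martin oxidation of the only free hydroxyl (C1) gives the cyclodecane-1,3-dione 31; aqueous acid then removes the tertiary triethylsilyl group, the freed C10 hydroxyl adds across the ring to the C3 carbonyl (5-exo-trig hemiketalisation to 33) and loss of water towards C2 gives the vinylogous ester, that is the 3(2H)-furanone. The closest known reaction type is the acid-mediated desilylation and cyclodehydration of α′-silyloxy-1,3-diketones to 3(2H)-furanones, used here in a transannular sense. No new stereocentre is created: C10 comes unchanged from (R)-linalool, C3 becomes trigonal and the epimeric C1 centre is erased by the oxidation. The step needs chemoselectivity for the C10 hydroxyl over the C5 hydroxyl, which could close a bridging pyranone onto C1; this is secured by the more robust secondary TBS ether at C5, removed only in step 23. Regiochemistry is unambiguous, because attack of the C10 oxygen on C1 would give an oxirane and dehydration can only go towards C2 since C4 carries no hydrogen. Closure across the ring should be easy because the C10 oxygen and C3 are held in a 1,4-relationship and the product is the natural bridged framework with C2=C3 trans within the carbocycle.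

Step 23
Reactants: 34 the O-TBS furanone
Product: 35 the target, CNP0409337.2
Conditions: HF·pyridine, pyridine, THF, 0 °C to rt
Reagents that add atoms: none
Why: Fluoride-mediated desilylation with buffered HF·pyridine is mild enough for the α-methylene lactone, the furanone and the ester and frees the C5 hydroxyl.

Compound list
1 | (R)-(−)-linalool | C=C[C@](C)(O)CCC=C(C)C | starting material
2 | (3R)-3,7-dimethyl-3-(triethylsilyloxy)octa-1,6-diene | C=C[C@](C)(O[Si](CC)(CC)CC)CCC=C(C)C | intermediate
3 | secondary ozonide of the 6,7-alkene of 2 | C=C[C@](C)(O[Si](CC)(CC)CC)CCC1OOC(C)(C)O1 | intermediate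
4 | (4R)-4-methyl-4-(triethylsilyloxy)hex-5-enal | C=C[C@](C)(O[Si](CC)(CC)CC)CCC=O | intermediate
5 | (2R,4R)-4-methyl-2-(N-phenylaminooxy)-4-(triethylsilyloxy)hex-5-enal | C=C[C@](C)(O[Si](CC)(CC)CC)C[C@@H](ONc1ccccc1)C=O | intermediate
6 | (2R,4R)-4-methyl-2-(N-phenylaminooxy)-4-(triethylsilyloxy)hex-5-en-1-ol | C=C[C@](C)(O[Si](CC)(CC)CC)C[C@@H](ONc1ccccc1)CO | intermediate
7 | (2R,4R)-4-methyl-4-(triethylsilyloxy)hex-5-ene-1,2-diol | C=C[C@](C)(O[Si](CC)(CC)CC)C[C@@H](O)CO | intermediate
8 | (4R)-2-(4-methoxyphenyl)-4-[(2R)-2-methyl-2-(triethylsilyloxy)but-3-enyl]-1,3-dioxolane | C=C[C@](C)(O[Si](CC)(CC)CC)C[C@@H]1COC(c2ccc(OC)cc2)O1 | intermediate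
9 | (2R,4R)-2-(4-methoxybenzyloxy)-4-methyl-4-(triethylsilyloxy)hex-5-en-1-ol | C=C[C@](C)(O[Si](CC)(CC)CC)C[C@@H](OCc1ccc(OC)cc1)CO | intermediate
10 | 2-deoxy-L-ribose, open-chain form | O=CC[C@@H](O)[C@@H](O)CO | starting material
11 | 2-deoxy-L-ribose diethyl dithioacetal | CCSC(SCC)C[C@@H](O)[C@@H](O)CO | intermediate
12 | (1R)-1-[(4S)-2,2-dimethyl-1,3-dioxolan-4-yl]-3,3-bis(ethylsulfanyl)propan-1-ol | CCSC(SCC)C[C@@H](O)[C@@H]1COC(C)(C)O1 | intermediate
13 | tert-butyldimethylsilyl ether of 12 | CCSC(SCC)C[C@@H](O[Si](C)(C)C(C)(C)C)[C@@H]1COC(C)(C)O1 | intermediate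
14 | (3R)-3-(tert-butyldimethylsilyloxy)-3-[(4S)-2,2-dimethyl-1,3-dioxolan-4-yl]propanal | O=CC[C@@H](O[Si](C)(C)C(C)(C)C)[C@@H]1COC(C)(C)O1 | intermediate
15 | Mannich base, 2-(dimethylaminomethyl) derivative of 14 | O=CC(CN(C)C)[C@@H](O[Si](C)(C)C(C)(C)C)[C@@H]1COC(C)(C)O1 | intermediate
16 | 2-{(R)-(tert-butyldimethylsilyloxy)[(4S)-2,2-dimethyl-1,3-dioxolan-4-yl]methyl}prop-2-enal | O=CC(=C)[C@@H](O[Si](C)(C)C(C)(C)C)[C@@H]1COC(C)(C)O1 | intermediate
17 | (E)-oxime of 16 | O/N=C/C(=C)[C@@H](O[Si](C)(C)C(C)(C)C)[C@@H]1COC(C)(C)O1 | intermediate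
18 | hydroximoyl chloride from 17 | ON=C(Cl)C(=C)[C@@H](O[Si](C)(C)C(C)(C)C)[C@@H]1COC(C)(C)O1 | intermediate
19 | nitrile oxide from 18 | [O-][N+]#CC(=C)[C@@H](O[Si](C)(C)C(C)(C)C)[C@@H]1COC(C)(C)O1 | intermediate
20 | isoxazoline alcohol (5R 8R 10R; C1 epimers) | OC[C@H](OCc1ccc(OC)cc1)C[C@@](C)(O[Si](CC)(CC)CC)C1CC(=NO1)C(=C)[C@@H](O[Si](C)(C)C(C)(C)C)[C@@H]1COC(C)(C)O1 | intermediate
21 | isoxazoline aldehyde | O=C[C@H](OCc1ccc(OC)cc1)C[C@@](C)(O[Si](CC)(CC)CC)C1CC(=NO1)C(=C)[C@@H](O[Si](C)(C)C(C)(C)C)[C@@H]1COC(C)(C)O1 | intermediate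
22 | Baylis–Hillman-type adduct (C7 epimers) | C=C(C(=O)OC)C(O)[C@H](OCc1ccc(OC)cc1)C[C@@](C)(O[Si](CC)(CC)CC)C1CC(=NO1)C(=C)[C@@H](O[Si](C)(C)C(C)(C)C)[C@@H]1COC(C)(C)O1 | intermediate
23 | (Z)-allylic bromide | BrC/C(C(=O)OC)=C\[C@H](OCc1ccc(OC)cc1)C[C@@](C)(O[Si](CC)(CC)CC)C1CC(=NO1)C(=C)[C@@H](O[Si](C)(C)C(C)(C)C)[C@@H]1COC(C)(C)O1 | intermediate
24 | bromo aldehyde | BrC/C(C(=O)OC)=C\[C@H](OCc1ccc(OC)cc1)C[C@@](C)(O[Si](CC)(CC)CC)C1CC(=NO1)C(=C)[C@@H](O[Si](C)(C)C(C)(C)C)C=O | intermediate
25 | macrocyclic hydroxy ester (C5–C8 and C10 arranged as in the target) | C=C(C(=O)OC)[C@H]1[C@H](O)[C@H](O[Si](C)(C)C(C)(C)C)C(=C)C2=NOC(C2)[C@](C)(O[Si](CC)(CC)CC)C[C@H]1OCc3ccc(OC)cc3 | intermediate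
26 | macrocyclic lactone, 8-OPMB (5R 6S 7R 8R 10R) | C=C1C(=O)O[C@H]2[C@H]1[C@H](OCc3ccc(OC)cc3)C[C@@](C)(O[Si](CC)(CC)CC)C4CC(=NO4)C(=C)[C@H]2O[Si](C)(C)C(C)(C)C | intermediate
27 | macrocyclic lactone, C8 alcohol | C=C1C(=O)O[C@H]2[C@H]1[C@H](O)C[C@@](C)(O[Si](CC)(CC)CC)C3CC(=NO3)C(=C)[C@H]2O[Si](C)(C)C(C)(C)C | intermediate
28 | macrocyclic lactone, C8 3-methylbutanoate | C=C1C(=O)O[C@H]2[C@H]1[C@H](OC(=O)CC(C)C)C[C@@](C)(O[Si](CC)(CC)CC)C3CC(=NO3)C(=C)[C@H]2O[Si](C)(C)C(C)(C)C | intermediate
29 | β-hydroxy imine | C=C1C(=O)O[C@H]2[C@H]1[C@H](OC(=O)CC(C)C)C[C@@](C)(O[Si](CC)(CC)CC)C(O)CC(=N)C(=C)[C@H]2O[Si](C)(C)C(C)(C)C | intermediate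
30 | β-hydroxy ketone (C1 epimers) | C=C1C(=O)O[C@H]2[C@H]1[C@H](OC(=O)CC(C)C)C[C@@](C)(O[Si](CC)(CC)CC)C(O)CC(=O)C(=C)[C@H]2O[Si](C)(C)C(C)(C)C | intermediate
31 | cyclodecane-1,3-dione, 10-OTES | C=C1C(=O)O[C@H]2[C@H]1[C@H](OC(=O)CC(C)C)C[C@@](C)(O[Si](CC)(CC)CC)C(=O)CC(=O)C(=C)[C@H]2O[Si](C)(C)C(C)(C)C | intermediate
32 | α′-hydroxy-1,3-dione | C=C1C(=O)O[C@H]2[C@H]1[C@H](OC(=O)CC(C)C)C[C@@](C)(O)C(=O)CC(=O)C(=C)[C@H]2O[Si](C)(C)C(C)(C)C | intermediate
33 | bridged hemiketal | C=C1C(=O)O[C@H]2[C@H]1[C@H](OC(=O)CC(C)C)C[C@@]1(C)OC(O)(CC1=O)C(=C)[C@H]2O[Si](C)(C)C(C)(C)C | intermediate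
34 | O-TBS furanone | C=C1C(=O)O[C@H]2[C@H]1[C@H](OC(=O)CC(C)C)C[C@@]1(C)OC(=CC1=O)C(=C)[C@H]2O[Si](C)(C)C(C)(C)C | intermediate
35 | CNP0409337.2 | C=C1C(=O)O[C@H]2[C@H]1[C@H](OC(=O)CC(C)C)C[C@@]1(C)OC(=CC1=O)C(=C)[C@H]2O | target

Total step count: 23. Longest linear sequence: 17 steps (steps 7–12 then 13–23; the branch from 1, steps 1–6 then 13–23, is equally long).

Steps most likely to fail

Step 18. What may go wrong: intermolecular allylation may compete with ring closure, and facial control at the C6 aldehyde may be lost in the strained cyclic transition state, so that the alkoxide forms on the wrong face. Fallback: the C6 configuration is corrected after ring closure instead of during it. Setting out from 24, the CrCl2 cyclisation is run without the acid treatment and the C6-epimeric hydroxy ester F1 is collected (any cis-lactone is opened in the next operation). LiOH in THF/H2O, safe because no other ester is present at this stage, gives the hydroxy acid F2. Lactonisation under Mitsunobu conditions (PPh3, diisopropyl azodicarboxylate, toluene, 0 °C) closes the lactone with inversion at C6 and returns to the route at 26.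

Step 22. What may go wrong: the free 2-methylene-1,3-dione formed by the oxidation may suffer conjugate addition or retro-Claisen cleavage faster than desilylation and ring closure. Fallback: the oxygen bridge is closed before the oxidation. Setting out from 30, TsOH·H2O in wet THF removes the triethylsilyl group, the C10 hydroxyl ketalises the C3 ketone across the ring and dehydration gives the bridged 2,3-dihydrofuran-3-ol F3, a cyclic enol ether that still carries the C1 carbinol. MnO2 in CH2Cl2 then oxidises this allylic-type alcohol to the vinylogous ester, which returns to the route at 34.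

Step 15. What may go wrong: the aluminium reagent may add to or reduce the isoxazoline C=N, or C8 may epimerise through enolisation of the α-alkoxy aldehyde. Fallback: the acrylate unit is built by aldol addition and elimination instead of by a vinyl metal. Setting out from 21, the lithium enolate of methyl 3-(dimethylamino)propanoate (LDA, THF, −78 °C) gives the β-hydroxy-α-(dimethylaminomethyl) ester F4. N-Methylation with MeI and elimination of trimethylamine with DBU give the same Baylis–Hillman-type adduct and return to the route at 22.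

Further compounds
F1 | step 18 | C6-epimeric macrocyclic hydroxy ester | C=C(C(=O)OC)[C@H]1[C@@H](O)[C@H](O[Si](C)(C)C(C)(C)C)C(=C)C2=NOC(C2)[C@](C)(O[Si](CC)(CC)CC)C[C@H]1OCc3ccc(OC)cc3
F2 | step 18 | C6-epimeric macrocyclic hydroxy acid | C=C(C(=O)O)[C@H]1[C@@H](O)[C@H](O[Si](C)(C)C(C)(C)C)C(=C)C2=NOC(C2)[C@](C)(O[Si](CC)(CC)CC)C[C@H]1OCc3ccc(OC)cc3
F3 | step 22 | bridged 2,3-dihydrofuran-3-ol (C1 carbinol, C2=C3 enol ether, 5-OTBS) | C=C1C(=O)O[C@H]2[C@H]1[C@H](OC(=O)CC(C)C)C[C@@]1(C)OC(=CC1O)C(=C)[C@H]2O[Si](C)(C)C(C)(C)C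
F4 | step 15 | β-hydroxy-α-(dimethylaminomethyl) ester from 21 | COC(=O)C(CN(C)C)C(O)[C@H](OCc1ccc(OC)cc1)C[C@@](C)(O[Si](CC)(CC)CC)C1CC(=NO1)C(=C)[C@@H](O[Si](C)(C)C(C)(C)C)[C@@H]1COC(C)(C)O1
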